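0.0344 M is the number I carry here: the crossover concentration, the [second end groups] at which rings and links form equally fast. I read it from the first dawn reading, 6.3 % rings beside 10.6 % links at 0.0578 M. It rests on an assumption: the ring step's rate ignores [second end groups] while the link step's rate follows it, so the ratio of rings to links being made, a selectivity factor, is the crossover divided by [second end groups].

| flask | first end groups | second end groups | temperature | remark | time |
|---|---|---|---|---|---|
| autumn | 0.055 M | 0.0578 M | −20 °C | run made earlier |  |
| dawn | 0.028 M | 0.0578 M | −20 °C | run made earlier |  |
| oak | 0.055 M (fed, over 40 min) | 0.0578 M | −20 °C | all else is in the flask from the start; the feed brings no volume worth counting | 1.5 h |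
| cedar | 0.055 M | 0.0578 M (fed, over 40 min) |  | the addition at −40 °C, then warmed to −20 °C; the feed brings no volume worth counting | 1.5 h |
| alder | 0.055 M | 0.0578 M (fed, over 40 min) | −20 °C | all else is in the flask from the start; the feed brings no volume worth counting | 1.5 h |
| birch | 0.055 M | 0.0578 M | −20 °C | everything together at the start | 1.5 h |

| run | time / min | rings / % | links / % |
|---|---|---|---|
| autumn | 20.0 | 43.8 | 29.0 |
| autumn | 40.0 | 49.3 | 24.7 |
| autumn | 50.0 | 49.9 | 23.4 |
| autumn | 80.0 | 54.4 | 22.3 |
| autumn | 90.0 | 54.4 | 22.3 |
| dawn | 0.667 | 6.3 | 10.6 |
| dawn | 1.33 | 11.7 | 17.4 |
| dawn | 2.50 | 18.5 | 25.6 |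
| dawn | 5.00 | 27.5 | 33.9 |
| dawn | 10.0 | 34.6 | 37.9 |

(scatter of a reading: 0.5 percentage points)

* the flask with the highest amount of rings, in percent of the first end groups charged ("all alike" if they lie within 1.5 percentage points) (oak / cedar / alder / birch / all alike)
* final rings, as a percentage of the first end groups charged, in oak
* final rings, as a percentage of the first end groups charged, in cedar
* final rings, as a percentage of the first end groups charged, in alder
* final rings, as a percentage of the first end groups charged, in birch

Turn the question round: what must be true for alder, fed with second end groups at −20 °C, to give the most rings rather than the fewest? First, [second end groups] must end the feed below the crossover, so at least 0.0234 M must be used by then. The autumn run holds 0.0407 M in rings and links at 40.0 min, more than that; this sum is a lower bound on what it has used, and that run had its full charge present from the start, so this measures the margin without proving it.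

Second, the assumption must hold. In the dawn run the ratio of rings to links standing reads 0.913 at 10.0 min, when rings and links account for a fall of [second end groups] to 0.0375 M, and the crossover over that gives 0.917 for the ratio being made, which is a different quantity from the ratio standing. Links falling in the autumn run could also raise such a ratio, so this is a reading and no proof. Still, I commit to alder above birch, provided waiting first end groups survive.

The forecast differs: it names birch, with 53 % for oak, 48 % for cedar, 54 % for birch and 27 % for alder, where feeding, in its words, “leaves A waiting and decaying”, A being first end groups.

Alder ends highest, at 83.9 %, above birch's 55.0 %, oak's 53.1 % and cedar's 49.5 %.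

    first end groups + second end groups → links (k = 3.10 L mol⁻¹ min⁻¹, Ea = 50.0 kJ mol⁻¹)
    first end groups + second end groups → rings, rate k2*[first end groups] as long as [second end groups] is above zero (k = 0.110 min⁻¹, Ea = 79.0 kJ mol⁻¹)
    first end groups ⇌ dormant form (K = 1.50, k = 0.0630 min⁻¹, Ea = 84.0 kJ mol⁻¹, ΔH = −48.0 kJ mol⁻¹)
    links ⇌ isomer of the product (K = 0.960, k = 0.0230 min⁻¹, Ea = 79.0 kJ mol⁻¹, ΔH = −22.0 kJ mol⁻¹)
    (constants at −20 °C)

In alder, the dormant form stands at 21.8 % at 0.667 h and at 5.57 % at 1.50 h. At the first of those times alder's [second end groups] is 0.0176 M, below the crossover, which gives 1.95 rings being made per link. In cedar, warmed by then, [second end groups] at 1.50 h is 0.00650 M, so the crossover gives 5.29, and the ring step there uses second end groups 5.5 times as fast as the link step.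

Readings and results come from a simulation with constants of no real substance; the scatter is artificial.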